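Assumption: the target is achiral, so the racemic cyclobutenones 6 and 13 are used as such, and [4-(benzyloxy)-3-formylphenyl]boronic acid 7 is taken as a catalogue building block.

Abbreviation used in names: ArB = 2-(benzyloxy)-5-[4-(benzyloxy)benzyl]phenyl, the protected ring B.

## The problem

The target (C36H34O6) has no stereocentre; five benzene rings are joined only by CH2 and CH2CH2 links, so the whole difficulty is positional. Ring A is pentasubstituted. Numbered as a phenol, C1 carries OH, C2 and C4 each a 4-hydroxybenzyl group, C3 the CH2CH2 bridge to ring B, C5 the OMe group and C6 the only hydrogen. C2, C3 and C4 are three adjacent carbon-substituted positions, with the two benzyl groups flanking the bridge, while C6, the most nucleophilic position of the resorcinol, must stay free. This is the opposite of what electrophilic substitution favours. The two oxygens of ring A must be told apart (one OH, one OMe), and ring B must carry its benzyl group para and the bridge ortho to its OH. Four phenols are free in the product, and 4-hydroxybenzyl–arene bonds can ionize to quinone methides under acid or oxidation. The phenols therefore stay masked until a mild last step, and the masks must come off beside an aryl methyl ether. The enabling feature is the unit O–C1–C6(H)–C5–O of ring A: a resorcinol monoether with an unsubstituted CH between the oxygens, whose other ring atoms C2, C3 and C4 bear only carbon groups, those on C2 and C4 being identical. This is the pattern that a vinylketene (C1 to C4) and methoxyacetylene (C5, C6) give in a cyclobutenone–ynol ether benzannulation. Because the C2 and C4 arms are equal, the four-carbon partner is itself built from two molecules of one three-carbon ynol ether.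

## Retrosynthesis

**22 to 21.** The CH2CH2 bridge is drawn as C≡C and the four phenols as benzyl ethers. One hydrogenation of 21 then forms the bridge and frees every phenol. The alkyne lets ring B enter earlier as an acetylide, and no separate deprotection step is needed. The forward reaction must leave the diarylmethane C–C bonds and the OMe group untouched.

**21 to 13 + 16 (key).** Ring A is cut at C4–C5 and C6–C1. C5 and C6 become methoxyacetylene 16; C1 to C4 become the four ring carbons of cyclobutenone 13, with C1 as its carbonyl. A Friedel–Crafts cut at the benzyl groups would leave the regiochemical problem unsolved. Here the ring is built with all five substituents in place and with OH (from the ketene carbonyl) and OMe (from 16) already differentiated. Precursor 13 has no aromatic ring A at all. The forward reaction needs a regioselective ketene–ynol ether [2+2] addition followed by two electrocyclic steps through 17, 18, 19 and 20.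

**13 to 6 + 10.** The bond from ring A C3 to the alkyne carbon is cut: lithium acetylide 11 adds to the vinylogous ester 6, and acid transposes the carbonyl through carbinol 12. Because C2 and C4 of 6 carry the same benzyl group, 1,2-addition/transposition and addition–elimination give the same 13, so no regiochemical demand remains.

**6 to two molecules of 4.** The four-membered ring is cut into aldoketene 5 and ynol ether 4, and 5 is itself 4 after loss of ethene. One compound therefore supplies C1, C2, C4 and both benzyl arms of ring A. The forward reaction needs only heat, and the polarity of the ynol ether fixes the orientation.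

**4 to 1 + 2.** The propargylic C–C bond is cut: lithium ethoxyacetylide 3 is alkylated by benzylic bromide 2.

**10 to 8 to 7 + 2.** The alkyne carbon comes from a one-carbon homologation of aldehyde 8 through diazoalkene 9. The diarylmethane bond of 8 comes from a benzyl–aryl Suzuki–Miyaura coupling of 7 with the same bromide 2. Bromide 2 is thus the source of all three 4-hydroxybenzyl groups.

**16 to 14.** Methoxyacetylene is made by double elimination from chloroacetal 14 through its sodium salt 15.

## Roads not taken

**Alternative 1:** the most obvious cut is at the three ArCH2–arene bonds, giving the parent bibenzyl 3-[2-(2-hydroxyphenyl)ethyl]-5-methoxyphenol A1 and three equivalents of 4-hydroxybenzyl alcohol A2. The forward key step is an acid-promoted Friedel–Crafts benzylation through the quinone methide of A2, as in the biosynthesis. Ring A of A1 has three activated CH positions and ring B two. Exactly three of the five must react, the two on ring A being the most hindered, while the most nucleophilic one between the oxygens must stay free. Each benzylation makes the arene richer, and A2 condenses with itself. The chosen plan fixes every position by construction and needs no selectivity among like positions.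

**Alternative 2:** the bridge is cut at ring A, giving the fully substituted iodide 1-(benzyloxy)-2,4-bis[4-(benzyloxy)benzyl]-3-iodo-5-methoxybenzene A3 and alkyne 10. The forward key step is a Sonogashira coupling to the pentabenzyl diarylalkyne A4, followed by hydrogenation. This only moves the problem: A3 is as hard to make as ring A itself, needing two regioselective C-benzylations of a 5-iodoresorcinol ether and a separate differentiation of the oxygens. Coupling at an iodide flanked by two benzyl groups would also be slow. The benzannulation makes the same ring from a four-membered precursor in one operation.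

**Alternative 3:** ring A is built at the cyclohexane oxidation level. Enone (E)-3-[4-(benzyloxy)benzyl]-6-(ArB)hex-3-en-2-one A5 and diethyl 2-[4-(benzyloxy)benzyl]malonate A6 would be joined by Michael addition and Claisen closure. Decarboxylation and dehydrogenation would give the symmetric resorcinol A7, which would then be monomethylated. The conjugate addition joins a tertiary carbanion to an α,β-disubstituted enone and is reversible and congested. Aromatizing a fully substituted ring needs oxidants that endanger the benzylic positions. The OH/OMe differentiation is only statistical, and A5 needs several steps of its own. The chosen route reaches the aromatic level and the differentiated oxygens directly.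

Key step: step 7

## Steps

Step 1
Reactants: 1 ethoxyacetylene; 2 4-(benzyloxy)benzyl bromide
Product: 4 1-(benzyloxy)-4-(3-ethoxyprop-2-yn-1-yl)benzene, via lithium ethoxyacetylide 3 (not isolated)
Conditions: 1, n-BuLi, THF, −78 °C; then 2, DMPU, −78 °C to rt; chromatography on Et3N-deactivated silica
Reagents that add atoms: none
Why: Alkylation of a lithium alkoxyacetylide by a reactive benzylic bromide (SN2) in a dipolar cosolvent; the acetylide is too weak a base to isomerize the product to an allene.

Step 2
Reactants: 4 1-(benzyloxy)-4-(3-ethoxyprop-2-yn-1-yl)benzene (two molecules)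
Product: 6 2,4-bis[4-(benzyloxy)benzyl]-3-ethoxycyclobut-2-en-1-one (racemic), via ketene 5 (not isolated)
Conditions: toluene (about 1 M), 110 °C, sealed tube, N2
Reagents that add atoms: none
Why: Thermal retro-ene loss of ethene from a 1-ethoxyalkyne gives aldoketene 5, which unchanged 4 traps in a ketene–ynol ether [2+2] cycloaddition (ketene carbonyl carbon to the benzyl-bearing alkyne carbon), the known self-condensation of 1-ethoxyalkynes to 3-ethoxy-2,4-dialkylcyclobutenones; the C4 stereocentre forms racemic and is erased in step 7.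

Step 3
Reactants: 2 4-(benzyloxy)benzyl bromide; 7 [4-(benzyloxy)-3-formylphenyl]boronic acid
Product: 8 2-(benzyloxy)-5-[4-(benzyloxy)benzyl]benzaldehyde
Conditions: Pd(PPh3)4 (3 mol %), K3PO4, toluene–H2O (20:1), 80 °C
Reagents that add atoms: none
Why: Suzuki–Miyaura coupling of a benzylic bromide with an arylboronic acid; oxidative addition into the benzylic C–Br bond is fast, the nearly anhydrous phosphate medium limits solvolysis of the electron-rich bromide, and the aldehyde and benzyl ethers are inert.

Step 4
Reactants: 8 2-(benzyloxy)-5-[4-(benzyloxy)benzyl]benzaldehyde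
Product: 10 1-(benzyloxy)-4-[4-(benzyloxy)benzyl]-2-ethynylbenzene, via diazoalkene 9 (not isolated)
Conditions: dimethyl (1-diazo-2-oxopropyl)phosphonate, K2CO3, MeOH–THF, 0 °C to rt
Reagents that add atoms: dimethyl (1-diazo-2-oxopropyl)phosphonate, CC(=O)C(=[N+]=[N-])P(=O)(OC)OC
Why: Seyferth–Gilbert homologation with the Ohira–Bestmann reagent: methanolysis frees the diazomethylphosphonate anion, a Horner–Wadsworth–Emmons-type olefination gives diazoalkene 9, and loss of N2 with 1,2-hydride shift gives the terminal alkyne under carbonate conditions that spare the ethers and the diarylmethane.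

Step 5
Reactants: 10 1-(benzyloxy)-4-[4-(benzyloxy)benzyl]-2-ethynylbenzene; 6 2,4-bis[4-(benzyloxy)benzyl]-3-ethoxycyclobut-2-en-1-one
Product: 13 2,4-bis[4-(benzyloxy)benzyl]-3-[(ArB)ethynyl]cyclobut-2-en-1-one (racemic), via lithium acetylide 11 (not isolated), via carbinol 12 (not isolated)
Conditions: 10, n-BuLi, THF, −78 °C; then 6, −78 to −40 °C; then 1 M aq HCl, THF, 0 °C to rt
Reagents that add atoms: water, O
Why: 1,2-Addition of a lithium acetylide to a vinylogous ester and acid-promoted ionization and hydrolysis (Stork–Danheiser-type carbonyl transposition); since C2 and C4 of 6 bear the same benzyl group, 1,2-addition/transposition and addition–elimination lead to the same 13, and deprotonation at C4 is disfavoured because the resulting enolate would be cyclobutadiene-like.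

Step 6
Reactants: 14 chloroacetaldehyde dimethyl acetal
Product: 16 methoxyacetylene, via sodium methoxyacetylide 15 (not isolated)
Conditions: NaNH2 (3 equiv), liquid NH3, −33 °C; then sat. aq NH4Cl, −20 °C; distilled into cold toluene
Reagents that add atoms: none
Why: Two successive base-induced eliminations (methanol, then HCl) with sodium amide give the sodium salt of the ynol ether, freed by mild protonation; the standard preparation of this low-boiling alkyne, handled cold as a toluene solution.

Step 7
Reactants: 13 2,4-bis[4-(benzyloxy)benzyl]-3-[(ArB)ethynyl]cyclobut-2-en-1-one; 16 methoxyacetylene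
Product: 21 2,4-bis[4-(benzyloxy)benzyl]-3-[(ArB)ethynyl]-5-methoxyphenol, via vinylketene 17 (not isolated), via methoxycyclobutenone 18 (not isolated), via dienylketene 19 (not isolated), via cyclohexadienone 20 (not isolated)
Conditions: 16 (3 equiv), toluene, sealed tube, 80 °C then 110 °C
Reagents that add atoms: none
Why: Danheiser benzannulation of a cyclobutenone with an alkoxyacetylene, the closest known reaction type. Conrotatory 4π opening of 13 (only the C1–C4 bond can open) gives vinylketene 17, with the C4 benzyl group turned outward so that hydrogen sits inside. The ketene C=C of 17 adds to 16 in a [2+2] cycloaddition whose orientation is set by the ynol ether polarity (unsubstituted alkyne carbon to the ketene carbonyl carbon), giving the four-membered ring of 18. 4π opening of 18 gives dienylketene 19; this opening is reversible, so only the rotamer with the alkenyl group cis to the ketene goes on. Ring A closes by 6π disrotatory electrocyclization between the ketene carbon and the CH(benzyl) terminus to give dienone 20, which tautomerizes irreversibly to phenol 21. No stereocentre survives: the C4 centre of 13 and the quaternary centre of 18 both become aromatic carbons. The step needs regioselectivity in the [2+2] addition, secured by the oxygen of 16, which places OMe meta to the new OH with the CH between them. It also needs chemoselectivity for 16 over the diaryl alkyne, secured because only the ynol ether is nucleophilic enough for a ketene; the inward hydrogen at the terminus excludes a 1,5-hydrogen shift and eases closure.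

Step 8
Reactants: 21 2,4-bis[4-(benzyloxy)benzyl]-3-[(ArB)ethynyl]-5-methoxyphenol
Product: 22 2,4-bis(4-hydroxybenzyl)-3-{2-[2-hydroxy-5-(4-hydroxybenzyl)phenyl]ethyl}-5-methoxyphenol (target)
Conditions: H2 (1 to 3 atm), Pd/C (10 %), EtOAc–MeOH, rt
Reagents that add atoms: none
Why: Heterogeneous hydrogenation saturates the diarylalkyne to the CH2CH2 bridge and hydrogenolyses the four O-benzyl ethers in one operation; diarylmethane C–C bonds, the aryl methyl ether and the arenes are inert under these conditions, and no stereocentre is involved.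

## Compound list

1 | ethoxyacetylene (ethoxyethyne) | C#COCC | starting material
2 | 4-(benzyloxy)benzyl bromide | BrCc1ccc(OCc2ccccc2)cc1 | starting material
3 | lithium ethoxyacetylide | [Li]C#COCC | intermediate
4 | 1-(benzyloxy)-4-(3-ethoxyprop-2-yn-1-yl)benzene | CCOC#CCc1ccc(OCc2ccccc2)cc1 | intermediate
5 | 3-[4-(benzyloxy)phenyl]prop-1-en-1-one (aldoketene) | O=C=CCc1ccc(OCc2ccccc2)cc1 | intermediate
6 | 2,4-bis[4-(benzyloxy)benzyl]-3-ethoxycyclobut-2-en-1-one (racemic) | CCOC1=C(Cc2ccc(OCc3ccccc3)cc2)C(=O)C1Cc1ccc(OCc2ccccc2)cc1 | intermediate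
7 | [4-(benzyloxy)-3-formylphenyl]boronic acid | O=Cc1cc(B(O)O)ccc1OCc1ccccc1 | starting material
8 | 2-(benzyloxy)-5-[4-(benzyloxy)benzyl]benzaldehyde | O=Cc1cc(Cc2ccc(OCc3ccccc3)cc2)ccc1OCc1ccccc1 | intermediate
9 | 1-(benzyloxy)-4-[4-(benzyloxy)benzyl]-2-(2-diazoethenyl)benzene (diazoalkene) | [N-]=[N+]=C=Cc1cc(Cc2ccc(OCc3ccccc3)cc2)ccc1OCc1ccccc1 | intermediate
10 | 1-(benzyloxy)-4-[4-(benzyloxy)benzyl]-2-ethynylbenzene | C#Cc1cc(Cc2ccc(OCc3ccccc3)cc2)ccc1OCc1ccccc1 | intermediate
11 | lithium acetylide of 10 | [Li]C#Cc1cc(Cc2ccc(OCc3ccccc3)cc2)ccc1OCc1ccccc1 | intermediate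
12 | 2,4-bis[4-(benzyloxy)benzyl]-3-ethoxy-1-[(ArB)ethynyl]cyclobut-2-en-1-ol (carbinol, isomer mixture) | CCOC1=C(Cc2ccc(OCc3ccccc3)cc2)C(O)(C#Cc2cc(Cc3ccc(OCc4ccccc4)cc3)ccc2OCc2ccccc2)C1Cc1ccc(OCc2ccccc2)cc1 | intermediate
13 | 2,4-bis[4-(benzyloxy)benzyl]-3-[(ArB)ethynyl]cyclobut-2-en-1-one (racemic) | O=C1C(Cc2ccc(OCc3ccccc3)cc2)=C(C#Cc2cc(Cc3ccc(OCc4ccccc4)cc3)ccc2OCc2ccccc2)C1Cc1ccc(OCc2ccccc2)cc1 | intermediate
14 | chloroacetaldehyde dimethyl acetal (2-chloro-1,1-dimethoxyethane) | ClCC(OC)OC | starting material
15 | sodium methoxyacetylide | [Na]C#COC | intermediate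
16 | methoxyacetylene (methoxyethyne) | C#COC | intermediate
17 | 2-[4-(benzyloxy)benzyl]-3-[(ArB)ethynyl]-5-[4-(benzyloxy)phenyl]penta-1,3-dien-1-one (vinylketene, C5 trans to C2 across C3=C4) | O=C=C(Cc1ccc(OCc2ccccc2)cc1)/C(C#Cc1cc(Cc2ccc(OCc3ccccc3)cc2)ccc1OCc1ccccc1)=C/Cc1ccc(OCc2ccccc2)cc1 | intermediate
18 | 4-[4-(benzyloxy)benzyl]-3-methoxycyclobut-2-en-1-one bearing at C4 also the 1-[(ArB)ethynyl]-3-[4-(benzyloxy)phenyl]prop-1-en-1-yl group (racemic) | O=C1C=C(OC)C1(Cc2ccc(OCc3ccccc3)cc2)/C(C#Cc2cc(Cc3ccc(OCc4ccccc4)cc3)ccc2OCc2ccccc2)=C/Cc2ccc(OCc3ccccc3)cc2 | intermediate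
19 | 4-[4-(benzyloxy)benzyl]-5-[(ArB)ethynyl]-3-methoxy-7-[4-(benzyloxy)phenyl]hepta-1,3,5-trien-1-one (dienylketene, C2 and C5 cis across C3=C4) | O=C=C/C(OC)=C(Cc1ccc(OCc2ccccc2)cc1)\C(C#Cc1cc(Cc2ccc(OCc3ccccc3)cc2)ccc1OCc1ccccc1)=C\Cc1ccc(OCc2ccccc2)cc1 | intermediate
20 | 4,6-bis[4-(benzyloxy)benzyl]-5-[(ArB)ethynyl]-3-methoxycyclohexa-2,4-dien-1-one (racemic) | O=C1C=C(OC)C(Cc2ccc(OCc3ccccc3)cc2)=C(C#Cc2cc(Cc3ccc(OCc4ccccc4)cc3)ccc2OCc2ccccc2)C1Cc1ccc(OCc2ccccc2)cc1 | intermediate
21 | 2,4-bis[4-(benzyloxy)benzyl]-3-[(ArB)ethynyl]-5-methoxyphenol | COc1cc(O)c(Cc2ccc(OCc3ccccc3)cc2)c(C#Cc2cc(Cc3ccc(OCc4ccccc4)cc3)ccc2OCc2ccccc2)c1Cc1ccc(OCc2ccccc2)cc1 | intermediate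
22 | 2,4-bis(4-hydroxybenzyl)-3-{2-[2-hydroxy-5-(4-hydroxybenzyl)phenyl]ethyl}-5-methoxyphenol | COc1cc(O)c(Cc2ccc(O)cc2)c(CCc2cc(Cc3ccc(O)cc3)ccc2O)c1Cc1ccc(O)cc1 | target

## Step count and risks

Total steps: 8. Longest linear sequence: 5 steps (steps 1, 2, 5, 7, 8, or equally steps 3, 4, 5, 7, 8).

**Step 7 (key step).** The likeliest failure is diversion of the cross-conjugated vinylketene 17 before the [2+2] addition. Its ketene carbon is fully substituted, so cycloaddition with the volatile ynol ether may be slower than oligomerization through the conjugated alkyne or O-acylation of the product phenol by 17. Any aryl ester formed by acylation can be cleaved by mild methanolysis. The fallback removes the alkyne before the pericyclic cascade, so that a plain 3-alkylcyclobutenone, the best-precedented substrate class, is used. It sets out from aldehyde 8 and returns to the route at target 22.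
- Wittig methylenation of 8 (Ph3P=CH2, THF) would give 1-(benzyloxy)-4-[4-(benzyloxy)benzyl]-2-ethenylbenzene F1.
- Hydroboration–oxidation (9-BBN, then H2O2, NaOH) would give 2-(ArB)ethanol F2.
- Iodination (I2, PPh3, imidazole) would give 1-(benzyloxy)-4-[4-(benzyloxy)benzyl]-2-(2-iodoethyl)benzene F3.
- Iodine–lithium exchange (t-BuLi, Et2O, −78 °C), addition to 6 and acid hydrolysis as in step 5 would give 2,4-bis[4-(benzyloxy)benzyl]-3-[2-(ArB)ethyl]cyclobut-2-en-1-one F4.
- Benzannulation of F4 with 16 as in step 7 would give 2,4-bis[4-(benzyloxy)benzyl]-3-[2-(ArB)ethyl]-5-methoxyphenol F5.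
- Hydrogenolysis of F5 as in step 8 would give 22.

**Step 2.** Two things may go wrong. Product 6 may ring-open at the reaction temperature and be consumed by unreacted 4, or ketene 5 may dimerize with itself before it is trapped. The fallback generates the ketene at room temperature from another source. It sets out from 4 and returns at 6. Commercial 3-[4-(benzyloxy)phenyl]propanoic acid F6 would be converted with oxalyl chloride and catalytic DMF into 3-[4-(benzyloxy)phenyl]propanoyl chloride F7. Slow addition of Et3N to F7 and 4 in CH2Cl2 at rt would form 5 by dehydrohalogenation in the presence of the ynol ether and give 6 by the same [2+2] addition.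

**Step 5.** The acid treatment of carbinol 12 may fail by ring opening of the cyclobutenol, or by capture of the propargylic cation at the alkyne terminus in place of the ethoxy-bearing carbon. The fallback replaces the addition–transposition by a cross-coupling. It sets out from 6 and returns at 13. Hydrolysis of 6 (aq HCl, THF) would give 2,4-bis[4-(benzyloxy)benzyl]-3-hydroxycyclobut-2-en-1-one F8. Tf2O and 2,6-lutidine (CH2Cl2, −78 °C) would give the enol triflate 2,4-bis[4-(benzyloxy)benzyl]-3-oxocyclobut-1-en-1-yl trifluoromethanesulfonate F9. Sonogashira coupling of F9 with 10 (Pd(PPh3)2Cl2, CuI, i-Pr2NH, THF, rt) would give 13.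

**Step 8.** The hydrogenation may stall at the hindered stilbene stage, and hydrogenolysis may stay incomplete as free phenols build up on the catalyst. The fallback separates the two tasks. It sets out from 21 and returns at 22. Diimide reduction of the alkyne (TsNHNH2, NaOAc, THF–H2O, reflux) would give 2,4-bis[4-(benzyloxy)benzyl]-3-[2-(ArB)ethyl]-5-methoxyphenol F5. The benzyl ethers would then be cleaved with BCl3 and pentamethylbenzene (CH2Cl2, −78 °C), which leaves the aryl methyl ether intact, to give 22.

## Further compounds

F1 | step 7 | 1-(benzyloxy)-4-[4-(benzyloxy)benzyl]-2-ethenylbenzene | C=Cc1cc(Cc2ccc(OCc3ccccc3)cc2)ccc1OCc1ccccc1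
F2 | step 7 | 2-{2-(benzyloxy)-5-[4-(benzyloxy)benzyl]phenyl}ethanol | OCCc1cc(Cc2ccc(OCc3ccccc3)cc2)ccc1OCc1ccccc1
F3 | step 7 | 1-(benzyloxy)-4-[4-(benzyloxy)benzyl]-2-(2-iodoethyl)benzene | ICCc1cc(Cc2ccc(OCc3ccccc3)cc2)ccc1OCc1ccccc1
F4 | step 7 | 2,4-bis[4-(benzyloxy)benzyl]-3-(2-{2-(benzyloxy)-5-[4-(benzyloxy)benzyl]phenyl}ethyl)cyclobut-2-en-1-one | O=C1C(Cc2ccc(OCc3ccccc3)cc2)=C(CCc2cc(Cc3ccc(OCc4ccccc4)cc3)ccc2OCc2ccccc2)C1Cc1ccc(OCc2ccccc2)cc1
F5 | step 7 | 2,4-bis[4-(benzyloxy)benzyl]-3-(2-{2-(benzyloxy)-5-[4-(benzyloxy)benzyl]phenyl}ethyl)-5-methoxyphenol | COc1cc(O)c(Cc2ccc(OCc3ccccc3)cc2)c(CCc2cc(Cc3ccc(OCc4ccccc4)cc3)ccc2OCc2ccccc2)c1Cc1ccc(OCc2ccccc2)cc1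
F6 | step 2 | 3-[4-(benzyloxy)phenyl]propanoic acid | OC(=O)CCc1ccc(OCc2ccccc2)cc1
F7 | step 2 | 3-[4-(benzyloxy)phenyl]propanoyl chloride | ClC(=O)CCc1ccc(OCc2ccccc2)cc1
F8 | step 5 | 2,4-bis[4-(benzyloxy)benzyl]-3-hydroxycyclobut-2-en-1-one | O=C1C(Cc2ccc(OCc3ccccc3)cc2)=C(O)C1Cc1ccc(OCc2ccccc2)cc1
F9 | step 5 | 2,4-bis[4-(benzyloxy)benzyl]-3-oxocyclobut-1-en-1-yl trifluoromethanesulfonate | O=C1C(Cc2ccc(OCc3ccccc3)cc2)=C(OS(=O)(=O)C(F)(F)F)C1Cc1ccc(OCc2ccccc2)cc1
F0 | step 8 | none | none
A1 | alternative 1 | 3-[2-(2-hydroxyphenyl)ethyl]-5-methoxyphenol | COc1cc(O)cc(CCc2ccccc2O)c1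
A2 | alternative 1 | 4-hydroxybenzyl alcohol | OCc1ccc(O)cc1
A3 | alternative 2 | 1-(benzyloxy)-2,4-bis[4-(benzyloxy)benzyl]-3-iodo-5-methoxybenzene | COc1cc(OCc2ccccc2)c(Cc2ccc(OCc3ccccc3)cc2)c(I)c1Cc1ccc(OCc2ccccc2)cc1
A4 | alternative 2 | 1-(benzyloxy)-2,4-bis[4-(benzyloxy)benzyl]-3-({2-(benzyloxy)-5-[4-(benzyloxy)benzyl]phenyl}ethynyl)-5-methoxybenzene | COc1cc(OCc2ccccc2)c(Cc2ccc(OCc3ccccc3)cc2)c(C#Cc2cc(Cc3ccc(OCc4ccccc4)cc3)ccc2OCc2ccccc2)c1Cc1ccc(OCc2ccccc2)cc1
A5 | alternative 3 | (E)-3-[4-(benzyloxy)benzyl]-6-{2-(benzyloxy)-5-[4-(benzyloxy)benzyl]phenyl}hex-3-en-2-one | CC(=O)/C(Cc1ccc(OCc2ccccc2)cc1)=C/CCc1cc(Cc2ccc(OCc3ccccc3)cc2)ccc1OCc1ccccc1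
A6 | alternative 3 | diethyl 2-[4-(benzyloxy)benzyl]malonate | CCOC(=O)C(Cc1ccc(OCc2ccccc2)cc1)C(=O)OCC
A7 | alternative 3 | 4,6-bis[4-(benzyloxy)benzyl]-5-(2-{2-(benzyloxy)-5-[4-(benzyloxy)benzyl]phenyl}ethyl)benzene-1,3-diol | Oc1cc(O)c(Cc2ccc(OCc3ccccc3)cc2)c(CCc2cc(Cc3ccc(OCc4ccccc4)cc3)ccc2OCc2ccccc2)c1Cc1ccc(OCc2ccccc2)cc1
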